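Start from the small charge of protic impurity in this flask, 3.60 mM against 0.18 M of starting material, and count it as a debt of 2.00 % of that starting material, one for one, which is my assumption.

the same everywhere: starting material 0.18 M

|  | first nucleophile | second nucleophile | protic impurity | remark | time |
|---|---|---|---|---|---|
| zeta | 0.18 M | 0.90 M | 2.4 mM | run made earlier |  |
| theta | 0.18 M | 0.90 M | 5.4 mM | run made earlier |  |
| eta | 0.18 M | 0.45 M | 3.6 mM | run made earlier |  |
| flask | 0.180 M | 0.900 M | 3.60 mM |  | 3.0 h |

| run | time / h | target / % | other capture product / % | starting material / % |
|---|---|---|---|---|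
| zeta | 0.250 | 10.5 | 7.0 | 78.7 |
| zeta | 0.417 | 13.8 | 10.6 | 68.6 |
| zeta | 0.833 | 17.7 | 20.2 | 48.4 |
| zeta | 1.50 | 18.0 | 30.4 | 27.6 |
| zeta | 3.00 | 14.8 | 42.8 | 7.5 |
| theta | 0.250 | 10.8 | 6.3 | 78.5 |
| theta | 0.833 | 17.5 | 18.5 | 47.8 |
| theta | 1.33 | 19.1 | 27.5 | 30.2 |
| theta | 2.00 | 16.6 | 35.1 | 17.5 |
| theta | 3.00 | 13.8 | 41.6 | 7.5 |
| eta | 0.667 | 20.6 | 9.8 | 55.1 |
| eta | 1.33 | 25.7 | 19.7 | 31.1 |
| eta | 2.00 | 24.5 | 25.9 | 17.6 |
| eta | 2.50 | 24.9 | 29.7 | 11.6 |
| eta | 3.00 | 24.2 | 32.6 | 8.2 |

(readings scatter by 0.5 percentage points)

- the earlier runs were read with a standard deviation of 0.5 percentage points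
- a reading or a percentage of target counts all its forms, free or not

1. ratio of target to other capture product at 80 s
2. ratio of target to other capture product at 3.0 h
3. which of target and other capture product there is more of at 3.0 h

At 1.33 h theta keeps 30.2 % of its starting material and eta 31.1 %, with 0.90 M and 0.45 M of second nucleophile, so read the loss as a step without nucleophile, whose product the two nucleophiles then share.

Use the symmetric case as zero: a nucleophile with no preference would give target over other capture product equal to the charge ratio, 0.200 in zeta. The bench rule divides the first reading's product ratio by that. But in zeta at 0.250 h the readings leave 3.80 % unaccounted, more than the debt of 1.33 %, so take the rest as target lost onward, which is again my assumption. Count instead everything that passed through the first nucleophile: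

first share = starting material lost − other capture product − impurity debt

preference = (first share / other capture product) × (second nucleophile / first nucleophile)

Zeta's first share is 13.0 %, giving 9.26; theta gives 9.68. Take their mean, 9.47, a pure number read from scattered readings, as the preference (selectivity factor), so expect a ratio of target to other capture product of 1.89 in this flask at 80 s.

The border shows in zeta: target is 0.810 of the first share at 0.250 h but 0.306 at 3.00 h. So for 3.0 h drop the rule and bracket the flask between zeta's 0.346 and theta's 0.332, with other capture product ahead.

The forecast gives 6 (3 to 14) at 80 s, apart from my figure, saying “I guess a ratio near 6, loosely”, and 0.34 (0.31 to 0.37) at 3.0 h, with other capture product ahead.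

The flask gives 1.92 at 80 s and 0.335 at 3.0 h, with 14.2 % of target against 42.6 % of other capture product.

    starting material ⇌ intermediate (K = 0.0330, k = 2.40 × 10⁻⁴ /s)
    first nucleophile + intermediate → target (k = 6.30 /M/s)
    second nucleophile + intermediate → other capture product (k = 0.640 /M/s)
    crystals ⇌ target, rate k4*(cs4 - [target]) while solid is left; crystals form when [target] > cs4 (solubility = 0.0760 M, k = 0.0530 /s)
    first nucleophile + target → over-reaction product (k = 0.00270 /M/s)
    starting material + protic impurity → quenched substrate (k = 0.0480 /M/s)

In this flask at 0.720 h, capture gives the first nucleophile a half-life of 1.7 h and the second 17 h, ten times as long, and target and other capture product stand level at 0.714 h. Charge a neighbour flask with 0.045 M of starting material, the nucleophiles unchanged, and the preference again gives 1.89 at 80 s, where that neighbour shows 1.93, yet at 3.0 h it holds 48.7 % of over-reaction product against 5.59 % of target, each in percent of its starting material charged.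

(The earlier runs and the new flask were generated by integration on assumed constants; noise was put on by code.)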